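## The problem

The target is one cyclohexene ring, numbered here C1(OBz)–C2=C3–C4(OBz)–C5(OH)–C6(OH)(C7H2OH). The same numbers, and stereodescriptors based on them, are used for every intermediate. Four contiguous stereocentres (1S,4R,5S,6S) flank the alkene: the benzoates at C1 and C4 lie on one face (α), the hydroxyls at C5 and C6 on the other (β), and C7 sits on the α face, cis to O1. Five oxygens must be told apart (two acylated allylic secondary, one free secondary, one tertiary, one primary), so each should enter in a way that already distinguishes it from its neighbours. The trans C4/C5 pair is the signature of an anti epoxide opening. C1 can control C6 through a tether, but nothing on the ring can set C1, C4 and C5 in the absolute sense, so one catalyst-controlled step is needed. Allylic benzoates migrate to a neighbouring free hydroxyl under base (O4 to O5, O1 to O7). Any C6 ketone flanked by oxygenated C1 and C5 with a benzoate at C4 is one elimination away from a phenol, so basic conditions are excluded from the ketone stage onward. The enabling feature is that C7 and O1 are cis on adjacent ring atoms: a ring C1–O1–Si–C7–C6 can be closed from a silyl ether on O1 onto a C6 ketone, which fixes the quaternary centre.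

## Retrosynthesis

**Target 20 back to triol 16.** The O1 benzoate is cut last, because O1 is the anchor of the tether and cannot be acylated earlier. Triol 16 already carries the C4 benzoate and a TBS ether on O5. Going forward, the primary O7 must be blocked first (17), since it would otherwise be benzoylated before the hindered O1. Then O1 is benzoylated (19) and both silyl ethers are removed under acidic fluoride, which avoids benzoyl migration.

**Triol 16 back to oxasilolane 15.** The C7–O bond and the O1–H bond are traced to C7–Si and O1–Si. A Tamao–Fleming oxidation turns the silicon bridge into two hydroxyls in one operation. Silicon is therefore a traceless linker and C7 needs no separate oxidation-state adjustment.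

**Oxasilolane 15 back to ketone 13.** The C6–C7 bond is cut. An untethered hydroxymethyl nucleophile would meet α-oxygen substituents on both faces of the C6 carbonyl (O1 below, O5 above) with no clear bias. A CH2 unit hung from O1 can only reach the α face. The forward step must turn Si–CH2–Br into a nucleophile without reducing the ketone first.

**Ketone 13 back to cis-diol 10.** The O1–Si bond and the C6 carbonyl are traced to a C1/C6 cis-diol via 12. O1–H is allylic and flanked by an sp2 carbon. O6–H lies between two oxygenated carbons, one bearing the TBS ether. One equivalent of chlorosilane 11 should therefore go to O1, and the remaining hydroxyl is oxidised. Putting the tether on before the oxidation avoids handling a free, enolisable α-ketol.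

**Diol 10 back to vinyl epoxide 6 and benzoic acid 7.** The C4–O benzoate bond is cut: anti opening of 6 at its allylic carbon by benzoate gives 8 with the benzoate on C4 and the only free hydroxyl on C5. O4 and O5 are thus differentiated by construction, and C5 is silylated (9) before the acetonide is removed (10). The neighbouring options are weaker. Benzoylating a preformed C4/C5 diol needs a site selection. A route through a meso ene-diol with the acetonide on O5/O6 leaves those two oxygens without any structural handle, because each is trans to its outer neighbour and no ring can relay the information.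

**Epoxide 6 back to meso diene 5.** Both epoxide C–O bonds are cut. A catalyst-controlled epoxidation chooses one of the two enantiotopic alkenes of 5, while the acetonide steers the oxidant to the opposite face. This is the single enantio-determining event. It sets C4 and C5 and, through the choice of alkene, makes the acetonide carbons C1 and C6.

**Diene 5 back to cyclohexa-1,4-diene 1.** The two C–O bonds at C1/C6 come from a cis-dihydroxylation and the diene from loss of two HBr. The known sequence is bromination of one alkene (2), dihydroxylation of the other (3), acetonide formation (4) and double dehydrobromination. The stereocentres of racemic 2–4 disappear in meso 5.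

## Roads not taken

**Alternative 1:** The cut is the C6–C1 bond together with the C2=C3 alkene. The forward key step is an Ireland–Claisen rearrangement of silyl ketene acetal A1, derived from a gluco-configured δ-lactone carrying an (E)-2-alkoxyvinyl group on the ring-oxygen carbon. The [3,3] shift, forced through a boat because the lactone ring bridges the allyl vinyl ether, forms C6–C1, breaks C3–O and gives acid A2, with C7 as the carboxyl carbon.
- Merits: C4 and C5 come from the chiral pool. C6 and C1 are set together by chirality transfer. No catalyst-controlled step and no untested reaction type are involved.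
- Weak points: the lactone enolate has a β-alkoxy group at C5 and can eliminate before it is trapped. The ketene acetal is tetrasubstituted and the boat is strained. The sugar must be extended to an enol ether of defined geometry. A2 still needs two PMB ethers exchanged for benzoates, two benzyl ethers removed without touching the alkene, and the acid reduced.
- Comparison: absolute stereocontrol is more secure than in step 5 of the chosen plan, and that is a real advantage. The chosen plan offers in return a ring bought ready-made, a C4 benzoate in its final form from step 6, and far fewer protecting-group exchanges.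

**Alternative 2:** The cut is the C5–O/C4–O pair. The forward key step is a Katsuki–Sharpless epoxidation (Ti(OiPr)4, a dialkyl tartrate, tBuOOH) that desymmetrises the prochiral Birch-derived dienol A3, giving syn epoxy alcohol A4.
- Merits: the quaternary carbinol with C7 is present from the first steps and comes from cheap aromatic material. One catalytic step sets C6 and C5. Inversion at C4 by benzoate would give the correct trans C4/C5 pair.
- Weak points: tertiary, doubly allylic alcohols are slow and poorly selective substrates for the titanium tartrate system. A3 aromatises easily by ionisation. The epoxide carbon C4 of A4 has no allylic activation, so regioselective opening is uncertain. A4 lacks the C1 oxygen and has its alkene at C1=C2 with a CH2 at C3, so an oxidative allylic transposition with its own facial problem (O1 trans to the C6 hydroxyl) is still needed.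
- Comparison: its opening is shorter and cheaper than steps 1–5, and the C6–C7 bond is no issue at all; in both respects it is better. The chosen plan has the C1 oxygen and the C2=C3 alkene in place from the diene, and all four ring oxygens arise from two stereospecific events.

**Alternative 3:** The cut is the C3–C4 bond. The forward key step is a Nozaki–Hiyama–Kishi cyclisation of (Z)-iodoalkenyl aldehyde A5 (CrCl2, catalytic NiCl2) to cyclohexenol A6.
- Merits: A6 has a single free hydroxyl at C4, so benzoylation and one acidic deprotection would finish the synthesis. The C–C bond formation is mild and the Z geometry is carried into the ring.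
- Weak points: A5, with the quaternary C6, two further stereocentres and a (Z)-vinyl iodide, is a long acyclic synthesis in itself. C4 is created in the ring closure under substrate control only. The allylic benzoate next to the alkenylmetal can be lost. Chromium is used in excess.
- Comparison: its end game is shorter and cleaner than steps 12–15 of the chosen plan, which is a genuine advantage. The chosen plan sets C4 stereospecifically by epoxide opening and reaches its key intermediate from a commercial six-membered ring.

Key step: step 11

Assumption: the (S,S) enantiomer of the (salen)MnCl catalyst is taken to epoxidise the C4=C5 alkene of 5 on the face anti to the acetonide, by analogy with its known sense on cis-alkenes conjugated to an unsaturated group. If the sense is the opposite, the (R,R) catalyst is used and nothing else changes.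

## Route

Step 1
Reactants: 1 cyclohexa-1,4-diene
Product: 2 rac-trans-4,5-dibromocyclohexene
Conditions: Br2 (1.0 equiv), CH2Cl2, −78 °C
Reagents that add atoms: bromine, BrBr
Why: Electrophilic anti addition of one equivalent of bromine to one of two equivalent isolated alkenes; low temperature and slow addition hold back the tetrabromide, and the C–Br stereocentres are erased in step 4.

Step 2
Reactants: 2 rac-trans-4,5-dibromocyclohexene
Product: 3 rac-trans-4,5-dibromocyclohexane-cis-1,2-diol
Conditions: OsO4 (cat.), NMO, acetone/H2O, rt
Reagents that add atoms: N-methylmorpholine N-oxide, C[N+]1([O-])CCOCC1; water, O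
Why: Upjohn dihydroxylation adds both oxygens suprafacially; the two alkene faces of the C2-symmetric dibromide are equivalent, so one cis-diol forms, and its oxygens become O1 and O6.

Step 3
Reactants: 3 rac-trans-4,5-dibromocyclohexane-cis-1,2-diol
Product: 4 rac-trans-5,6-dibromo-2,2-dimethyl-cis-hexahydro-1,3-benzodioxole (acetonide of 3)
Conditions: 2,2-dimethoxypropane, p-TsOH (cat.), acetone, rt
Reagents that add atoms: 2,2-dimethoxypropane, COC(C)(C)OC
Why: Acid-catalysed transketalisation; a cis-1,2-diol on a six-membered ring closes the dioxolane readily.

Step 4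
Reactants: 4 rac-trans-5,6-dibromo-2,2-dimethyl-cis-hexahydro-1,3-benzodioxole
Product: 5 meso-cis-2,2-dimethyl-3a,7a-dihydro-1,3-benzodioxole (cis-5,6-isopropylidenedioxycyclohexa-1,3-diene)
Conditions: DBU (3 equiv), toluene, reflux
Reagents that add atoms: none
Why: Twofold E2 dehydrobromination, each bromide leaving with a hydrogen of the adjacent ring CH2, gives the conjugated diene; the product is meso and is used fresh because it dimerises on standing.

Step 5
Reactants: 5 meso diene acetonide
Product: 6 (1S,4S,5S,6S)-4,5-epoxy-1,6-O-isopropylidenecyclohex-2-ene-1,6-diol (epoxide on the β face, acetonide on the α face)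
Conditions: (S,S)-(salen)MnCl [chloro((1S,2S)-N,N′-bis(3,5-di-tert-butylsalicylidene)cyclohexane-1,2-diaminato)manganese] (5 mol %), 4-phenylpyridine N-oxide, aq. NaOCl (pH 11.3), CH2Cl2, 0 °C
Reagents that add atoms: sodium hypochlorite, [Na+].[O-]Cl
Why: Jacobsen–Katsuki epoxidation of a cis-disubstituted conjugated cyclic diene, a substrate class this catalyst handles well; the catalyst selects between the enantiotopic alkenes while the acetonide blocks the α face, so catalyst and substrate preferences reinforce each other for one enantiomer of the anti epoxide. This sets C4 and C5 and, with them, the absolute configuration of the whole route.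

Step 6
Reactants: 6 vinyl epoxide; 7 benzoic acid
Product: 8 (1S,4R,5S,6R)-4-O-benzoyl-1,6-O-isopropylidenecyclohex-2-ene-1,4,5,6-tetrol (free 5-OH)
Conditions: 7 (1.5 equiv), iPr2NEt (0.3 equiv), MeCN, 40 °C
Reagents that add atoms: none
Why: SN2 opening of the vinyl epoxide by benzoate at the allylic carbon C4 with inversion; C4 is activated by the adjacent π system and C5 is deactivated by the neighbouring acetal oxygen, while the buffered medium avoids an allyl cation. The trans C4-benzoate/C5-hydroxyl pair is set and O4 and O5 are differentiated by construction.

Step 7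
Reactants: 8 hydroxy benzoate
Product: 9 (1S,4R,5S,6S)-4-O-benzoyl-5-O-(tert-butyldimethylsilyl)-1,6-O-isopropylidenecyclohex-2-ene-1,4,5,6-tetrol
Conditions: TBSOTf, 2,6-lutidine, CH2Cl2, −78 → 0 °C
Reagents that add atoms: tert-butyldimethylsilyl trifluoromethanesulfonate, CC(C)(C)[Si](C)(C)OS(=O)(=O)C(F)(F)F
Why: Silylation of the only free hydroxyl with the reactive silyl triflate; the weak hindered base and low temperature prevent benzoyl migration from O4 to O5.

Step 8
Reactants: 9 silyl ether acetonide
Product: 10 (1S,4R,5R,6S)-4-O-benzoyl-5-O-(tert-butyldimethylsilyl)cyclohex-2-ene-1,4,5,6-tetrol (1,6-cis-diol)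
Conditions: CF3CO2H/H2O (4:1), CH2Cl2, 0 °C
Reagents that add atoms: none
Why: Acid-catalysed hydrolysis of the isopropylidene acetal; the hindered secondary TBS ether and the benzoate tolerate brief cold aqueous acid.

Step 9
Reactants: 10 cis-diol; 11 (bromomethyl)chlorodimethylsilane
Product: 12 (1S,4R,5R,6S)-4-O-benzoyl-1-O-[(bromomethyl)dimethylsilyl]-5-O-(tert-butyldimethylsilyl)cyclohex-2-ene-1,4,5,6-tetrol (free 6-OH)
Conditions: 11 (1.05 equiv), Et3N, CH2Cl2, −78 °C
Reagents that add atoms: none
Why: Site-selective monosilylation of a cis-diol at the less hindered hydroxyl: O1–H is allylic and flanked by an sp2 carbon, whereas O6–H lies between two oxygenated carbons next to the bulky TBS ether. The labile ether is carried on without chromatography.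

Step 10
Reactants: 12 silyl ether alcohol
Product: 13 (1S,4R,5S)-4-benzoyloxy-1-[(bromomethyl)dimethylsilyloxy]-5-(tert-butyldimethylsilyloxy)cyclohex-2-en-6-one (C6 ketone, target numbering)
Conditions: Dess–Martin periodinane, NaHCO3, CH2Cl2, 0 °C → rt
Reagents that add atoms: none
Why: Dess–Martin oxidation of the remaining secondary alcohol under buffered, non-basic conditions, which spare the labile silyl ether and avoid enolisation towards C5 and loss of the C4 benzoate; the ketone is used crude.

Step 11
Reactants: 13 C6 ketone with the (bromomethyl)dimethylsilyl ether on O1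
Product: 15 (1S,4R,5S,6R)-cis-fused 1,2-oxasilolane (SiMe2 bridging O1 and C7; 4-benzoate, 5-OTBS, β-hydroxyl at C6), via silylmethylsamarium diiodide 14 (not isolated)
Conditions: SmI2 (2.5 equiv), NiI2 (2 mol %), THF, −78 → 0 °C; pH 7 phosphate buffer
Reagents that add atoms: none
Why: Proposed new method: SmI2 reduces NiI2 to zerovalent nickel, which inserts into the Si–CH2–Br bond; transmetallation and a second electron from divalent samarium give the α-silyl organosamarium 14, a weakly basic carbanion equivalent without β-hydrogens that the O1–Si tether holds under the α face of the C6 carbonyl, to which it adds. The closest known reaction types are the samarium Barbier cyclisation of halo ketones, the Nishiyama–Stork radical cyclisation of (bromomethyl)dimethylsilyl ethers, and the addition of silylmethyl Grignard reagents to ketones followed by Tamao–Fleming oxidation; the tethered anionic delivery to a ketone has not been described. The ring C1–O–Si–C7–C6 closes in the 5-exo-trig mode. The one new stereocentre, C6, is controlled by C1: a three-atom O–Si–C bridge can only span cis positions of the six-membered ring, so C7 enters cis to O1 and the C6 hydroxyl ends on the β face next to O5. The step needs chemoselectivity for carbon–halogen activation over ketyl formation, which would expel the α-silyloxy groups at C1 or C5; nickel catalysis in THF without HMPA or a proton source addresses the bromide first, and both α-oxygens are silyl ethers, poor leaving groups under these conditions. Peterson elimination of the β-silyl alkoxide is disfavoured because the Si–C7–C6–O unit is locked in the ring far from syn-periplanar, and the neutral work-up avoids the acid-promoted anti pathway.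

Step 12
Reactants: 15 oxasilolane
Product: 16 (1S,4R,5S,6R)-4-O-benzoyl-5-O-(tert-butyldimethylsilyl)-6-(hydroxymethyl)cyclohex-2-ene-1,4,5,6-tetrol (free 1-, 6- and 7-OH)
Conditions: H2O2 (30% aq.), KF, KHCO3, THF/MeOH, rt
Reagents that add atoms: hydrogen peroxide, OO
Why: Tamao–Fleming oxidation: fluoride makes the alkoxysilane hypervalent, peroxide attacks silicon and C7 migrates from Si to O; hydrolysis of the Si–O bonds frees O1. The bicarbonate-buffered medium is tolerated by the benzoate and the TBS ether.

Step 13
Reactants: 16 triol
Product: 17 7-O-(tert-butyldimethylsilyl) ether of 16 (free 1- and 6-OH)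
Conditions: TBSCl (1.1 equiv), imidazole, CH2Cl2, 0 °C
Reagents that add atoms: tert-butyldimethylsilyl chloride, CC(C)(C)[Si](C)(C)Cl
Why: The primary hydroxyl silylates much faster than the hindered secondary O1–H next to the quaternary carbon or the tertiary O6–H; this blocks the site that would otherwise be benzoylated first.

Step 14
Reactants: 17 diol; 18 benzoyl chloride
Product: 19 (1S,4R,5S,6R)-1,4-di-O-benzoyl-5-O-(tert-butyldimethylsilyl)-6-[(tert-butyldimethylsilyloxy)methyl]cyclohex-2-ene-1,4,5,6-tetrol
Conditions: 18 (1.5 equiv), pyridine, DMAP (cat.), CH2Cl2, 0 °C → rt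
Reagents that add atoms: none
Why: DMAP-catalysed acylation of the only acylable hydroxyl; the tertiary C6 hydroxyl does not react under these conditions.

Step 15
Reactants: 19 bis-silyl ether dibenzoate
Product: 20 (1S,4R,5S,6S)-4-benzoyloxy-5,6-dihydroxy-6-(hydroxymethyl)cyclohex-2-en-1-yl benzoate (CNP0212417.1)
Conditions: HF·pyridine, pyridine, THF, 0 °C → rt
Reagents that add atoms: none
Why: Acidic fluoride cleaves both TBS ethers; the buffered acidic medium avoids the base-promoted benzoyl migrations (O4 to O5, O1 to O7) that a basic fluoride source would invite.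

## Compound list

1 | cyclohexa-1,4-diene | C1=CCC=CC1 | starting material
2 | rac-trans-4,5-dibromocyclohexene (one enantiomer drawn) | Br[C@@H]1CC=CC[C@H]1Br | intermediate
3 | rac-trans-4,5-dibromocyclohexane-cis-1,2-diol (one enantiomer drawn) | O[C@H]1C[C@@H](Br)[C@H](Br)C[C@H]1O | intermediate
4 | rac-trans-5,6-dibromo-2,2-dimethyl-cis-hexahydro-1,3-benzodioxole (one enantiomer drawn) | CC1(C)O[C@H]2C[C@@H](Br)[C@H](Br)C[C@H]2O1 | intermediate
5 | meso-cis-2,2-dimethyl-3a,7a-dihydro-1,3-benzodioxole | CC1(C)O[C@H]2C=CC=C[C@H]2O1 | intermediate
6 | (1S,4S,5S,6S)-4,5-epoxy-1,6-O-isopropylidenecyclohex-2-ene-1,6-diol | CC1(C)O[C@H]2C=C[C@@H]3O[C@@H]3[C@H]2O1 | intermediate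
7 | benzoic acid | OC(=O)c1ccccc1 | starting material
8 | (1S,4R,5S,6R)-4-O-benzoyl-1,6-O-isopropylidenecyclohex-2-ene-1,4,5,6-tetrol | CC1(C)O[C@H]2C=C[C@@H](OC(=O)c3ccccc3)[C@H](O)[C@H]2O1 | intermediate
9 | (1S,4R,5S,6S)-4-O-benzoyl-5-O-TBS-1,6-O-isopropylidenecyclohex-2-ene-1,4,5,6-tetrol | CC1(C)O[C@H]2C=C[C@@H](OC(=O)c3ccccc3)[C@H](O[Si](C)(C)C(C)(C)C)[C@H]2O1 | intermediate
10 | (1S,4R,5R,6S)-4-O-benzoyl-5-O-TBS-cyclohex-2-ene-1,4,5,6-tetrol | O[C@H]1C=C[C@@H](OC(=O)c2ccccc2)[C@H](O[Si](C)(C)C(C)(C)C)[C@H]1O | intermediate
11 | (bromomethyl)chlorodimethylsilane | C[Si](C)(Cl)CBr | starting material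
12 | (1S,4R,5R,6S)-4-O-benzoyl-1-O-[(bromomethyl)dimethylsilyl]-5-O-TBS-cyclohex-2-ene-1,4,5,6-tetrol | BrC[Si](C)(C)O[C@H]1C=C[C@@H](OC(=O)c2ccccc2)[C@H](O[Si](C)(C)C(C)(C)C)[C@H]1O | intermediate
13 | (1S,4R,5S)-4-benzoyloxy-1-[(bromomethyl)dimethylsilyloxy]-5-(TBS-oxy)cyclohex-2-en-6-one | BrC[Si](C)(C)O[C@H]1C=C[C@@H](OC(=O)c2ccccc2)[C@H](O[Si](C)(C)C(C)(C)C)C1=O | intermediate
14 | silylmethylsamarium diiodide derived from 13 (C7–SmI2) | I[Sm](I)C[Si](C)(C)O[C@H]1C=C[C@@H](OC(=O)c2ccccc2)[C@H](O[Si](C)(C)C(C)(C)C)C1=O | intermediate (not isolated)
15 | (1S,4R,5S,6R)-cis-fused 1,2-oxasilolane, SiMe2 between O1 and C7, 4-OBz, 5-OTBS, 6-OH | C[Si]1(C)O[C@H]2C=C[C@@H](OC(=O)c3ccccc3)[C@H](O[Si](C)(C)C(C)(C)C)[C@@]2(O)C1 | intermediate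
16 | (1S,4R,5S,6R)-4-O-benzoyl-5-O-TBS-6-(hydroxymethyl)cyclohex-2-ene-1,4,5,6-tetrol | O[C@H]1C=C[C@@H](OC(=O)c2ccccc2)[C@H](O[Si](C)(C)C(C)(C)C)[C@@]1(O)CO | intermediate
17 | 7-O-TBS ether of 16 | O[C@H]1C=C[C@@H](OC(=O)c2ccccc2)[C@H](O[Si](C)(C)C(C)(C)C)[C@@]1(O)CO[Si](C)(C)C(C)(C)C | intermediate
18 | benzoyl chloride | O=C(Cl)c1ccccc1 | starting material
19 | (1S,4R,5S,6R)-1,4-di-O-benzoyl-5,7-bis-O-TBS derivative | O=C(O[C@H]1C=C[C@@H](OC(=O)c2ccccc2)[C@H](O[Si](C)(C)C(C)(C)C)[C@@]1(O)CO[Si](C)(C)C(C)(C)C)c1ccccc1 | intermediate
20 | (1S,4R,5S,6S)-4-benzoyloxy-5,6-dihydroxy-6-(hydroxymethyl)cyclohex-2-en-1-yl benzoate | O=C(O[C@H]1C=C[C@@H](OC(=O)c2ccccc2)[C@H](O)[C@@]1(O)CO)c1ccccc1 | target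

Total step count: 15. Longest linear sequence: 15 steps (1 to 20).

## Least certain steps

**Step 11 (key step, proposed new method).** Electron transfer to the ketone may compete with activation of the C–Br bond, leading to reductive loss of the α-silyloxy groups or to pinacol coupling. The organometallic may also enolise the ketone, which triggers loss of benzoate. The fallback sets out from 13 and gives up the tether. Untethered addition of (isopropoxydimethylsilyl)methylmagnesium chloride, iPrOMe2SiCH2MgCl, in THF at −78 °C gives the tertiary carbinol F1. The oxidation conditions of step 12 then cleave the C7–Si bond and the labile O1 silyl ether together, so the sequence returns to the route at 16. Facial selectivity then rests on the substrate alone (the bulky TBS ether on the β face at C5 against the small silyl ether on O1) and is not assured; any C6 epimer would have to be removed at 16.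

**Step 5.** The catalyst may discriminate poorly between the two enantiotopic alkenes or between the two faces, and the diene may dimerise or be over-oxidised. The fallback sets out from 5. Epoxidation with mCPBA, which is known to go anti to the acetonide, gives 6 together with its enantiomer F2. Opening as in step 6 gives 8 together with its enantiomer F3. A lipase chosen to acetylate the unwanted enantiomer with vinyl acetate converts F3 into its acetate F4. Alcohol 8 is separated and re-enters the route before step 7. Half of the material is lost.

**Step 6.** Attack at C2 with allylic shift, or ionisation to an allyl cation, would erode regio- and stereocontrol. The fallback sets out from 6. Opening with KOH in DMSO/H2O under strictly SN2 conditions gives the trans-diol F5. Benzoylation with 18 in pyridine at −40 °C then takes the allylic, less hindered O4–H and returns to the route at 8.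

**Step 9.** The small chlorosilane may discriminate poorly between O1–H and O6–H, the silyl group may migrate between the cis hydroxyls, and the ether may hydrolyse on handling. The fallback sets out from 10. The bulkier Et3SiCl at −78 °C gives the 1-O-triethylsilyl ether F6, and Dess–Martin oxidation gives ketone F7. HF·pyridine buffered with pyridine removes the TES group in the presence of the TBS ether to give α-hydroxy ketone F8. Silylation with 11 then returns to the route at 13.

## Further compounds

F1 | step 11 | (1S,4R,5S,6R)-4-benzoyloxy-1-[(bromomethyl)dimethylsilyloxy]-6-[(isopropoxydimethylsilyl)methyl]-5-(TBS-oxy)cyclohex-2-en-6-ol | BrC[Si](C)(C)O[C@H]1C=C[C@@H](OC(=O)c2ccccc2)[C@H](O[Si](C)(C)C(C)(C)C)[C@@]1(O)C[Si](C)(C)OC(C)C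
F2 | step 5 | (1R,4R,5R,6R)-4,5-epoxy-1,6-O-isopropylidenecyclohex-2-ene-1,6-diol (enantiomer of 6) | CC1(C)O[C@@H]2C=C[C@H]3O[C@H]3[C@@H]2O1
F3 | step 5 | (1R,4S,5R,6S)-4-O-benzoyl-1,6-O-isopropylidenecyclohex-2-ene-1,4,5,6-tetrol (enantiomer of 8) | CC1(C)O[C@@H]2C=C[C@H](OC(=O)c3ccccc3)[C@@H](O)[C@@H]2O1
F4 | step 5 | 5-O-acetyl derivative of F3 | CC1(C)O[C@@H]2C=C[C@H](OC(=O)c3ccccc3)[C@@H](OC(C)=O)[C@@H]2O1
F5 | step 6 | (1S,4R,5S,6R)-1,6-O-isopropylidenecyclohex-2-ene-1,4,5,6-tetrol | CC1(C)O[C@H]2C=C[C@@H](O)[C@H](O)[C@H]2O1
F6 | step 9 | (1S,4R,5R,6S)-4-O-benzoyl-5-O-TBS-1-O-triethylsilylcyclohex-2-ene-1,4,5,6-tetrol | CC[Si](CC)(CC)O[C@H]1C=C[C@@H](OC(=O)c2ccccc2)[C@H](O[Si](C)(C)C(C)(C)C)[C@H]1O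
F7 | step 9 | (1S,4R,5S)-4-benzoyloxy-5-(TBS-oxy)-1-(triethylsilyloxy)cyclohex-2-en-6-one | CC[Si](CC)(CC)O[C@H]1C=C[C@@H](OC(=O)c2ccccc2)[C@H](O[Si](C)(C)C(C)(C)C)C1=O
F8 | step 9 | (1S,4R,5S)-4-benzoyloxy-1-hydroxy-5-(TBS-oxy)cyclohex-2-en-6-one | O[C@H]1C=C[C@@H](OC(=O)c2ccccc2)[C@H](O[Si](C)(C)C(C)(C)C)C1=O
A1 | alternative 1 | trimethylsilyl ketene acetal of the gluco-configured 2,3-di-O-benzyl-4-O-(4-methoxybenzyl) δ-lactone bearing an (E)-2-(4-methoxybenzyloxy)vinyl group on the ring-oxygen carbon | C[Si](C)(C)OC1=C(OCc2ccccc2)[C@@H](OCc2ccccc2)[C@H](OCc2ccc(OC)cc2)[C@H](O1)/C=C/OCc1ccc(OC)cc1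
A2 | alternative 1 | ring-contracted cyclohexene carboxylic acid (1,4-bis-PMB, 5,6-bis-benzyl ethers) | COc1ccc(cc1)CO[C@H]2C=C[C@@H](OCc3ccc(OC)cc3)[C@H](OCc4ccccc4)[C@@]2(OCc5ccccc5)C(=O)O
A3 | alternative 2 | 1-[(tert-butyldimethylsilyloxy)methyl]cyclohexa-2,5-dien-1-ol | OC1(CO[Si](C)(C)C(C)(C)C)C=CCC=C1
A4 | alternative 2 | syn epoxy alcohol from A3 | C1=CC[C@@H]2O[C@@H]2[C@@]1(O)CO[Si](C)(C)C(C)(C)C
A5 | alternative 3 | (Z)-iodoalkenyl aldehyde: C1 benzoate, C5/C6 acetonide, C7 TBS ether, C4 aldehyde | O=C[C@@H]1OC(C)(C)O[C@]1(CO[Si](C)(C)C(C)(C)C)[C@@H](OC(=O)c2ccccc2)/C=C\I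
A6 | alternative 3 | cyclohexenol with free C4 hydroxyl | O=C(O[C@H]1C=C[C@@H](O)[C@H](OC2(C)C)[C@@]1(O2)CO[Si](C)(C)C(C)(C)C)c1ccccc1
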